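**Retrosynthetic overview** (daucane numbering: ring A = C1–C5; ring B = C1, C5–C10; C14 = methylidene carbon on C8)
- The plan rests on one feature: the two oxygenated carbons of ring B, C6 and C9, are 1,4-related and C1 is quaternary, so a temporary C6–O–C9 oxolane can carry C10 onto C1.
- Late stage: target ⇐ desilylation ⇐ reagent-controlled reduction of the C9 enone ⇐ C8 methylenation ⇐ C6 vanillate ⇐ hydroboration of C5=C6 in the bicyclic C9 ketone.
- Ring B: the C1–C10 bond comes from a Claisen ring expansion of the exocyclic enol ether made from the C6 γ-lactone; C6–O breaks and C9 becomes the ketone.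
- The lactone comes from the ring A enal by C6 allylation, hydroboration and oxidative lactonisation; the enal comes from (S)-terpinen-4-ol by ozonolysis and aldol ring contraction.
- Ring order: ring A (chiral pool, C4 fixed), then the temporary oxolane, then ring B.

Key step: step 8

Assumption: (S)-(+)-terpinen-4-ol and the commercial solution of (−)-B-allyldiisopinocampheylborane are used in high enantiomeric purity; any minor enantiomer of 1 would leave as the separable C6 diastereomer after step 4.

**Step 1**
Reactants: 1 (S)-terpinen-4-ol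
Product: 2 (S)-terpinen-4-ol triethylsilyl ether
Conditions: Et3SiOSO2CF3, 2,6-lutidine, CH2Cl2, 0 °C to rt
Reagents that add atoms: triethylsilyl trifluoromethanesulfonate, CC[Si](CC)(CC)OS(=O)(=O)C(F)(F)F
Why: Silylation of the tertiary alcohol with a silyl triflate and a hindered pyridine base is standard, and the ether blocks retro-aldol and hemiketal side reactions of the hydroxyl in steps 2 and 3 while leaving the stereocenter untouched.

**Step 2**
Reactants: 2 (S)-terpinen-4-ol triethylsilyl ether
Product: 4 (S)-6-oxo-3-(propan-2-yl)-3-(triethylsilyloxy)heptanal, via ozonide 3 (not isolated)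
Conditions: O3, CH2Cl2, −78 °C; then PPh3, −78 °C to rt
Reagents that add atoms: ozone, [O-][O+]=O
Why: Ozonolysis with reductive work-up (dipolar cycloaddition to the ozonide, then phosphine reduction) cleaves the only alkene to the methyl ketone and the aldehyde without touching the silyl ether.

**Step 3**
Reactants: 4 (S)-6-oxo-3-(propan-2-yl)-3-(triethylsilyloxy)heptanal
Product: 6 (R)-2-methyl-5-(propan-2-yl)-5-(triethylsilyloxy)cyclopent-1-ene-1-carbaldehyde, via aldol adduct 5 (not isolated)
Conditions: piperidine (0.3 equiv), AcOH (0.3 equiv), toluene, 60 °C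
Reagents that add atoms: none
Why: In this amine-catalysed intramolecular aldol condensation the enamine of the more reactive aldehyde attacks the methyl ketone (5-exo-trig) and the adduct dehydrates to the conjugated enal, which contracts the six-membered ring to ring A with the silyloxy carbon becoming C4 in unchanged configuration.

**Step 4**
Reactants: 6 (R)-2-methyl-5-(propan-2-yl)-5-(triethylsilyloxy)cyclopent-1-ene-1-carbaldehyde; 7 (−)-B-allyldiisopinocampheylborane (the enantiomer built from (+)-α-pinene)
Product: 9 (S)-1-[(R)-2-methyl-5-(propan-2-yl)-5-(triethylsilyloxy)cyclopent-1-en-1-yl]but-3-en-1-ol, via O-borinate 8 (not isolated)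
Conditions: Et2O/pentane, −78 °C; then NaOH aq, H2O2, 0 °C to rt
Reagents that add atoms: none
Why: Brown allylboration through a closed chair transition state adds the allyl group to the Si face of the aldehyde under control of the isopinocampheyl ligands, which should override the bias of the C4 centre and set (6S), the C6 epimer being a separable diastereomer.

**Step 5**
Reactants: 9 (6S)-homoallylic alcohol
Product: 11 (S)-1-[(R)-2-methyl-5-(propan-2-yl)-5-(triethylsilyloxy)cyclopent-1-en-1-yl]butane-1,4-diol, via alkyl-9-BBN adduct 10 (not isolated)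
Conditions: 9-BBN (2.5 equiv), THF, 0 °C to rt; then NaOH aq, H2O2, 0 °C
Reagents that add atoms: hydrogen peroxide, OO
Why: Anti-Markovnikov hydroboration–oxidation with the bulky dialkylborane is selective for the monosubstituted alkene over the tetrasubstituted ring alkene and gives the primary C9 alcohol with C6 unchanged.

**Step 6**
Reactants: 11 (6S)-1,4-diol
Product: 13 (S)-5-[(R)-2-methyl-5-(propan-2-yl)-5-(triethylsilyloxy)cyclopent-1-en-1-yl]oxolan-2-one, via lactol 12 (not isolated)
Conditions: (2,2,6,6-tetramethylpiperidin-1-yl)oxyl (TEMPO, 0.2 equiv), PhI(OAc)2 (2.5 equiv), CH2Cl2, rt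
Reagents that add atoms: none
Why: In this oxidative lactonisation the nitroxyl catalyst oxidises the primary alcohol faster than the hindered secondary allylic one, the aldehyde closes to the five-membered lactol and this is oxidised on to the γ-lactone with the C6–O bond and its configuration intact.

**Step 7**
Reactants: 13 (6S)-γ-lactone
Product: 14 (S)-2-methylidene-5-[(R)-2-methyl-5-(propan-2-yl)-5-(triethylsilyloxy)cyclopent-1-en-1-yl]oxolane
Conditions: Cp2TiMe2 (2.5 equiv), toluene, 70 °C, dark; filtration through Et3N-deactivated basic Al2O3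
Reagents that add atoms: dimethyltitanocene, C[Ti](C)(C1C=CC=C1)C1C=CC=C1
Why: Petasis methylenation with the titanium methylidene formed thermally from dimethyltitanocene turns the lactone carbonyl into the exocyclic enol ether under non-acidic conditions that tolerate the silyl ether and do not enolise C8.

**Step 8**
Reactants: 14 exocyclic enol ether (6S)
Product: 15 (1R,4R)-4-(triethylsilyloxy)-14-nordauc-5-en-9-one
Conditions: degassed o-xylene, i-Pr2NEt (0.1 equiv), sealed base-washed glass tube, 170 °C
Reagents that add atoms: none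
Why: Heating drives a concerted, suprafacial [3,3] sigmatropic shift of the allyl vinyl ether array C10=C9–O–C6–C5=C1, which forms the C1–C10 bond and the C9 carbonyl while the allylic C6–O bond breaks and the alkene moves to C5=C6. The closest known reaction type is the thermal Claisen ring expansion of 2-methylidene-5-vinyloxolanes to cyclohept-4-enones, here with a cyclopentenyl group as the vinyl partner. Ring B is closed by ring expansion and not by a polar exo or endo cyclisation: oxolane carbons C7 and C8 become the two-carbon link of the carbocycle, and the five-membered ether forces a boat-like six-atom array in which only the cis C5=C6 alkene can form. The new quaternary stereocenter C1 is controlled by C6 through 1,3-chirality transfer, because the breaking C6–O bond and the forming C1–C10 bond must lie on the same face of the cyclopentene and the tether holds C7 cis to C1; with (6S) this is the face that carries the C4 isopropyl group, which gives (1R). The rearrangement must outrun migration of the exocyclic double bond into the oxolane ring and ionisation of the allylic C6–O bond, which the amine buffer, base-washed glass and exclusion of acid are meant to secure.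

**Step 9**
Reactants: 15 (1R,4R)-4-(triethylsilyloxy)-14-nordauc-5-en-9-one
Product: 16 (1R,4R)-9,9-(ethylenedioxy)-4-(triethylsilyloxy)-14-nordauc-5-ene
Conditions: Me3SiOCH2CH2OSiMe3, Me3SiOSO2CF3 (3 mol%), CH2Cl2, −78 °C; pyridine quench
Reagents that add atoms: 1,2-bis(trimethylsilyloxy)ethane, C[Si](C)(C)OCCO[Si](C)(C)C
Why: Silyl triflate-catalysed ketalisation with the bis-silyl ether of ethylene glycol (Noyori conditions) is aprotic and cold, so the unhindered C9 ketone should be masked without ionising the tertiary allylic silyl ether or moving the C5=C6 alkene.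

**Step 10**
Reactants: 16 C9 ketal
Product: 18 (1R,4R,5S,6S)-9,9-(ethylenedioxy)-4-(triethylsilyloxy)-14-nordaucan-6-ol, via C6 alkylborane 17 (not isolated)
Conditions: BH3·THF (3 equiv), THF, 0 °C to rt; then NaOH aq, H2O2, 0 °C to rt
Reagents that add atoms: hydrogen peroxide, OO
Why: Hydroboration–oxidation puts boron on the less substituted C6 and hydrogen on C5 in a syn addition and oxidises the C–B bond with retention; addition is expected on the face opposite the C1 methyl and the C4 silyloxy group, which sets H5 and the C6 hydroxyl cis to each other and the ring fusion trans.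

**Step 11**
Reactants: 19 vanillic acid
Product: 21 4-(tert-butyldimethylsilyloxy)-3-methoxybenzoic acid, via bis-silyl derivative 20 (not isolated)
Conditions: t-BuMe2SiCl (2.4 equiv), imidazole, DMF, rt; then AcOH/THF/H2O, rt
Reagents that add atoms: tert-butyldimethylsilyl chloride, CC(C)(C)[Si](C)(C)Cl
Why: Silylation of both acidic hydroxyls followed by selective hydrolysis of the labile silyl ester under mild aqueous acid leaves the phenol as its silyl ether and frees the carboxylic acid.

**Step 12**
Reactants: 18 C6 alcohol; 21 4-(tert-butyldimethylsilyloxy)-3-methoxybenzoic acid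
Product: 23 (1R,4R,5S,6S)-9,9-(ethylenedioxy)-4-(triethylsilyloxy)-14-nordaucan-6-yl 4-(tert-butyldimethylsilyloxy)-3-methoxybenzoate, via mixed anhydride 22 (not isolated)
Conditions: 2,4,6-Cl3C6H2COCl, Et3N, THF, rt; then 18, 4-(dimethylamino)pyridine, toluene, 60 °C
Reagents that add atoms: none
Why: Yamaguchi esterification through the mixed anhydride and an acylpyridinium ion acylates the hindered secondary C6 alcohol with retention, and doing so before the ketone is freed prevents a bridged C6–O–C9 hemiketal.

**Step 13**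
Reactants: 23 C6 ester C9 ketal
Product: 24 (1R,4R,5S,6S)-9-oxo-4-(triethylsilyloxy)-14-nordaucan-6-yl 4-(tert-butyldimethylsilyloxy)-3-methoxybenzoate
Conditions: pyridinium p-toluenesulfonate (0.3 equiv), acetone/H2O (10:1), 50 °C
Reagents that add atoms: water, O
Why: Mild acid-catalysed hydrolysis of the dioxolane regenerates the C9 ketone, while the aryl ester, the aryl silyl ether and the hindered tertiary silyl ether should survive.

**Step 14**
Reactants: 24 C9 ketone
Product: 28 (1R,4R,5S,6S)-9-oxo-4-(triethylsilyloxy)dauc-8(14)-en-6-yl 4-(tert-butyldimethylsilyloxy)-3-methoxybenzoate, via lithium enolate 25 (not isolated), via Mannich base 26 (not isolated), via methiodide 27 (not isolated)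
Conditions: LiN(SiMe3)2 (1.15 equiv), THF, −78 °C; CH2=NMe2+ I−, −78 °C to rt; then MeI, CH2Cl2, rt; then NaHCO3 aq, rt
Reagents that add atoms: Eschenmoser's salt, C=[N+](C)C.[I-]
Why: Kinetic deprotonation by the bulky amide should occur at C8 and not at C10, which is neopentylic next to quaternary C1, and the enolate then undergoes a Mannich reaction with Eschenmoser's salt followed by quaternisation and E1cB loss of trimethylamine to give the α-methylidene ketone.

**Step 15**
Reactants: 28 C8-methylidene C9 ketone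
Product: 30 (1R,4R,5S,6S,9S)-9-hydroxy-4-(triethylsilyloxy)dauc-8(14)-en-6-yl 4-(tert-butyldimethylsilyloxy)-3-methoxybenzoate, via catecholborate ester 29 (not isolated)
Conditions: (R)-2-methyl-CBS-oxazaborolidine ((3aR)-1-methyl-3,3-diphenyltetrahydro-1H,3H-pyrrolo[1,2-c][1,3,2]oxazaborole, 0.5 equiv), catecholborane (2 equiv), toluene/CH2Cl2, −78 °C; MeOH then aqueous work-up
Reagents that add atoms: none
Why: Corey–Bakshi–Shibata reduction with catecholborane gives 1,2-reduction of the enone under reagent control, with the α-branched alkenyl carbon C8 as the large group and C10 as the small one, so the (R)-catalyst should deliver hydride to the face that gives the (9S)-alcohol.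

**Step 16**
Reactants: 30 bis-silylated (9S)-allylic alcohol
Product: 31 (1R,4R,5S,6S,9S)-4,9-dihydroxydauc-8(14)-en-6-yl 4-hydroxy-3-methoxybenzoate (CNP0330487.1)
Conditions: HF·pyridine, pyridine/THF, 0 °C to rt
Reagents that add atoms: none
Why: Fluoride-mediated desilylation under buffered, weakly acidic conditions cleaves the aryl silyl ether and the tertiary triethylsilyl ether in one operation without acyl migration or allylic transposition and leaves all five stereocenters untouched.

**Compound list**
1 | (S)-terpinen-4-ol | CC1=CC[C@](O)(C(C)C)CC1 | starting material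
2 | (S)-terpinen-4-ol triethylsilyl ether | CC1=CC[C@](O[Si](CC)(CC)CC)(C(C)C)CC1 | intermediate
3 | ozonide of 2 (1,2,4-trioxolane across the former C=C; bridgehead configuration unassigned) | CC12CC[C@@](O[Si](CC)(CC)CC)(C(C)C)CC(OO1)O2 | intermediate
4 | (S)-6-oxo-3-(propan-2-yl)-3-(triethylsilyloxy)heptanal | CC(=O)CC[C@@](O[Si](CC)(CC)CC)(C(C)C)CC=O | intermediate
5 | aldol adduct, 2-hydroxy-2-methyl-5-(propan-2-yl)-5-(triethylsilyloxy)cyclopentane-1-carbaldehyde (new centres unassigned) | O=CC1C(C)(O)CC[C@@]1(O[Si](CC)(CC)CC)C(C)C | intermediate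
6 | (R)-2-methyl-5-(propan-2-yl)-5-(triethylsilyloxy)cyclopent-1-ene-1-carbaldehyde | O=CC1=C(C)CC[C@@]1(O[Si](CC)(CC)CC)C(C)C | intermediate
7 | (−)-B-allyldiisopinocampheylborane, from (+)-α-pinene | C=CCB([C@@H]1C[C@@H]2C[C@H]([C@H]1C)C2(C)C)[C@@H]1C[C@@H]2C[C@H]([C@H]1C)C2(C)C | starting material
8 | diisopinocampheylborinate of 9 | C=CC[C@H](OB([C@@H]1C[C@@H]2C[C@H]([C@H]1C)C2(C)C)[C@@H]1C[C@@H]2C[C@H]([C@H]1C)C2(C)C)C1=C(C)CC[C@@]1(O[Si](CC)(CC)CC)C(C)C | intermediate
9 | (S)-1-[(R)-2-methyl-5-(propan-2-yl)-5-(triethylsilyloxy)cyclopent-1-en-1-yl]but-3-en-1-ol | C=CC[C@H](O)C1=C(C)CC[C@@]1(O[Si](CC)(CC)CC)C(C)C | intermediate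
10 | B-alkyl-9-borabicyclo[3.3.1]nonane adduct of 9 (boron on the terminal carbon) | C(CC[C@H](O)C1=C(C)CC[C@@]1(O[Si](CC)(CC)CC)C(C)C)B1C2CCCC1CCC2 | intermediate
11 | (S)-1-[(R)-2-methyl-5-(propan-2-yl)-5-(triethylsilyloxy)cyclopent-1-en-1-yl]butane-1,4-diol | OCCC[C@H](O)C1=C(C)CC[C@@]1(O[Si](CC)(CC)CC)C(C)C | intermediate
12 | lactol, (5S)-5-(cyclopentenyl)oxolan-2-ol (anomeric centre unassigned) | OC1CC[C@H](O1)C1=C(C)CC[C@@]1(O[Si](CC)(CC)CC)C(C)C | intermediate
13 | (S)-5-[(R)-2-methyl-5-(propan-2-yl)-5-(triethylsilyloxy)cyclopent-1-en-1-yl]oxolan-2-one | O=C1CC[C@H](O1)C1=C(C)CC[C@@]1(O[Si](CC)(CC)CC)C(C)C | intermediate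
14 | (S)-2-methylidene-5-[(R)-2-methyl-5-(propan-2-yl)-5-(triethylsilyloxy)cyclopent-1-en-1-yl]oxolane | C=C1CC[C@H](O1)C1=C(C)CC[C@@]1(O[Si](CC)(CC)CC)C(C)C | intermediate
15 | (1R,4R)-4-(triethylsilyloxy)-14-nordauc-5-en-9-one | O=C1CCC=C2[C@](C)(CC[C@@]2(O[Si](CC)(CC)CC)C(C)C)C1 | intermediate
16 | (1R,4R)-9,9-(ethylenedioxy)-4-(triethylsilyloxy)-14-nordauc-5-ene | O1CCOC12CCC=C3[C@](C)(CC[C@@]3(O[Si](CC)(CC)CC)C(C)C)C2 | intermediate
17 | C6 alkylborane from 16 (drawn as the monoalkylborane; H5 and boron on the face opposite the C1 methyl) | O1CCOC12CC[C@H](B)[C@@H]3[C@](C)(CC[C@@]3(O[Si](CC)(CC)CC)C(C)C)C2 | intermediate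
18 | (1R,4R,5S,6S)-9,9-(ethylenedioxy)-4-(triethylsilyloxy)-14-nordaucan-6-ol | O1CCOC12CC[C@H](O)[C@@H]3[C@](C)(CC[C@@]3(O[Si](CC)(CC)CC)C(C)C)C2 | intermediate
19 | vanillic acid | COc1cc(C(=O)O)ccc1O | starting material
20 | tert-butyldimethylsilyl 4-(tert-butyldimethylsilyloxy)-3-methoxybenzoate | COc1cc(C(=O)O[Si](C)(C)C(C)(C)C)ccc1O[Si](C)(C)C(C)(C)C | intermediate
21 | 4-(tert-butyldimethylsilyloxy)-3-methoxybenzoic acid | COc1cc(C(=O)O)ccc1O[Si](C)(C)C(C)(C)C | intermediate
22 | mixed anhydride of 21 with 2,4,6-trichlorobenzoic acid | COc1cc(C(=O)OC(=O)c2c(Cl)cc(Cl)cc2Cl)ccc1O[Si](C)(C)C(C)(C)C | intermediate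
23 | (1R,4R,5S,6S)-9,9-(ethylenedioxy)-4-(triethylsilyloxy)-14-nordaucan-6-yl 4-(tert-butyldimethylsilyloxy)-3-methoxybenzoate | O1CCOC12CC[C@H](OC(=O)c3ccc(O[Si](C)(C)C(C)(C)C)c(OC)c3)[C@@H]3[C@](C)(CC[C@@]3(O[Si](CC)(CC)CC)C(C)C)C2 | intermediate
24 | (1R,4R,5S,6S)-9-oxo-4-(triethylsilyloxy)-14-nordaucan-6-yl 4-(tert-butyldimethylsilyloxy)-3-methoxybenzoate | O=C1CC[C@H](OC(=O)c2ccc(O[Si](C)(C)C(C)(C)C)c(OC)c2)[C@@H]2[C@](C)(CC[C@@]2(O[Si](CC)(CC)CC)C(C)C)C1 | intermediate
25 | lithium C8=C9 enolate of 24 | [Li]OC1=CC[C@H](OC(=O)c2ccc(O[Si](C)(C)C(C)(C)C)c(OC)c2)[C@@H]2[C@](C)(CC[C@@]2(O[Si](CC)(CC)CC)C(C)C)C1 | intermediate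
26 | C8 (dimethylamino)methyl ketone (C8 epimers) | O=C1C(CN(C)C)C[C@H](OC(=O)c2ccc(O[Si](C)(C)C(C)(C)C)c(OC)c2)[C@@H]2[C@](C)(CC[C@@]2(O[Si](CC)(CC)CC)C(C)C)C1 | intermediate
27 | trimethylammonium iodide of 26 | O=C1C(C[N+](C)(C)C)C[C@H](OC(=O)c2ccc(O[Si](C)(C)C(C)(C)C)c(OC)c2)[C@@H]2[C@](C)(CC[C@@]2(O[Si](CC)(CC)CC)C(C)C)C1.[I-] | intermediate
28 | (1R,4R,5S,6S)-9-oxo-4-(triethylsilyloxy)dauc-8(14)-en-6-yl 4-(tert-butyldimethylsilyloxy)-3-methoxybenzoate | C=C1C[C@H](OC(=O)c2ccc(O[Si](C)(C)C(C)(C)C)c(OC)c2)[C@@H]2[C@](C)(CC[C@@]2(O[Si](CC)(CC)CC)C(C)C)CC1=O | intermediate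
29 | catecholborate ester of 30 | C=C1C[C@H](OC(=O)c2ccc(O[Si](C)(C)C(C)(C)C)c(OC)c2)[C@@H]2[C@](C)(CC[C@@]2(O[Si](CC)(CC)CC)C(C)C)C[C@@H]1OB1Oc2ccccc2O1 | intermediate
30 | (1R,4R,5S,6S,9S)-9-hydroxy-4-(triethylsilyloxy)dauc-8(14)-en-6-yl 4-(tert-butyldimethylsilyloxy)-3-methoxybenzoate | C=C1C[C@H](OC(=O)c2ccc(O[Si](C)(C)C(C)(C)C)c(OC)c2)[C@@H]2[C@](C)(CC[C@@]2(O[Si](CC)(CC)CC)C(C)C)C[C@@H]1O | intermediate
31 | (1R,4R,5S,6S,9S)-4,9-dihydroxydauc-8(14)-en-6-yl 4-hydroxy-3-methoxybenzoate (CNP0330487.1) | C=C1C[C@H](OC(=O)c2ccc(O)c(OC)c2)[C@@H]2[C@](C)(CC[C@@]2(O)C(C)C)C[C@@H]1O | target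

**Step count**
Total: 16 steps. Longest linear sequence: 15 steps (steps 1–10 and 12–16 from (S)-terpinen-4-ol); step 11 is a one-step branch.

**Steps most likely to fail**

1. Step 10, facial selectivity of the hydroboration. The folded cycloheptene places C8 and C10 on the upper side of the C5=C6 alkene, and C4 carries its isopropyl group there, so addition syn to the C1 methyl may compete or dominate and give the cis-fused 5,6-diepimer. The fallback sets out from 16 and returns at 18, and uses lower-face attack to the opposite effect.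
 - Epoxidation (m-chloroperbenzoic acid, NaHCO3, CH2Cl2, 0 °C) should give the 5,6-epoxide with oxygen on the face of the C1 methyl F1.
 - Borohydride-catalysed borane opening (BH3·THF, LiBH4 cat., THF, 0 °C to rt) should deliver hydride to the tertiary C5 with inversion, giving the 6-epi alcohol with H5 already anti to the methyl F2.
 - Dess–Martin oxidation (NaHCO3, CH2Cl2) should give the trans-fused C6 ketone F3.
 - Dissolving-metal reduction (Li, NH3/THF, t-BuOH, −78 °C) should give the thermodynamically preferred equatorial alcohol, which is 18.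

2. Step 8, the Claisen ring expansion. Acid-catalysed migration of the exocyclic double bond into the oxolane ring, ionisation of the doubly allylic C6–O bond with loss of chirality transfer, or thermal loss of the allylic silyl ether could overtake the [3,3] shift at the temperature needed to form the quaternary centre. The fallback sets out from 14 and returns at 15.
 - The rearrangement is promoted below room temperature with a Lewis acid (i-Bu3Al, CH2Cl2, −78 °C to rt), which also reduces the new ketone in the flask and should give the C9 alcohol (1R,4R)-4-(triethylsilyloxy)-14-nordauc-5-en-9-ol as an epimer mixture F4.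
 - Dess–Martin oxidation (NaHCO3, CH2Cl2) then returns 15; the fidelity of C6-to-C1 transfer would have to be checked at this point.

3. Step 15, the C9 reduction. Substrate bias (hydride delivery anti to the pseudo-axial C1 methyl) may outweigh catalyst control and give the 9R epimer, and conjugate reduction of the reactive enone is a further possibility. The fallback sets out from 28 and returns at 30, accepting the substrate bias and then inverting.
 - Luche reduction (NaBH4, CeCl3·7H2O, MeOH, −78 °C) should give the (9R)-allylic alcohol F5.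
 - Mitsunobu inversion (PPh3, diisopropyl azodicarboxylate, ClCH2CO2H, THF, 0 °C to rt) should give the (9S)-chloroacetate F6.
 - Thiourea (NaHCO3, EtOH, 50 °C) should remove the chloroacetyl group selectively in the presence of the vanillate and both silyl ethers to give 30.

**Further compounds**
F1 | step 10 | 5,6-epoxide of 16 with oxygen on the face of the C1 methyl | O1CCOC12CC[C@H]3O[C@@]34[C@](C)(CC[C@@]4(O[Si](CC)(CC)CC)C(C)C)C2
F2 | step 10 | 6-epimer of 18 (6R alcohol, H5 anti to the C1 methyl) | O1CCOC12CC[C@@H](O)[C@@H]3[C@](C)(CC[C@@]3(O[Si](CC)(CC)CC)C(C)C)C2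
F3 | step 10 | trans-fused 9,9-(ethylenedioxy)-4-(triethylsilyloxy)-14-nordaucan-6-one | O1CCOC12CCC(=O)[C@@H]3[C@](C)(CC[C@@]3(O[Si](CC)(CC)CC)C(C)C)C2
F4 | step 8 | (1R,4R)-4-(triethylsilyloxy)-14-nordauc-5-en-9-ol (C9 epimers) | OC1CCC=C2[C@](C)(CC[C@@]2(O[Si](CC)(CC)CC)C(C)C)C1
F5 | step 15 | (9R)-epimer of 30 | C=C1C[C@H](OC(=O)c2ccc(O[Si](C)(C)C(C)(C)C)c(OC)c2)[C@@H]2[C@](C)(CC[C@@]2(O[Si](CC)(CC)CC)C(C)C)C[C@H]1O
F6 | step 15 | (9S)-chloroacetate of 30 | C=C1C[C@H](OC(=O)c2ccc(O[Si](C)(C)C(C)(C)C)c(OC)c2)[C@@H]2[C@](C)(CC[C@@]2(O[Si](CC)(CC)CC)C(C)C)C[C@@H]1OC(=O)CCl
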